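## Retrosynthetic overview

- **Feature:** ring D (O–CMe2–CH=CH, fused on C4'/C5' of ring B) is a prenyl chain that has lost two hydrogens and closed onto the 4'-oxygen. C3' carries the same chain untouched.
- **Ring D, formed last:** opening the O–CMe2 bond and restoring two hydrogens gives a 4'-hydroxy-3',5'-diprenylphenyl ring B. Its two prenyl groups are interchanged by rotation about C2–C1'. DDQ dehydrogenation followed by oxa-6π closure rebuilds ring D.
- **C2–C1' bond:** enantioselective Pd/PyOX 1,4-addition of a 4-silyloxy-3,5-diprenylphenylboronic acid to O-silylated 7-hydroxychromone sets 2R.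
- **Boronic acid:** it is made from 4-bromophenol by double ortho-C-prenylation in water, silylation and Br/Li/B exchange.
- **Ring order:** rings A/C (chromone) and ring B (bromophenol) are bought, they are joined at C2–C1', and ring D is the only ring built.

Key step: step 7

Assumption: (S)-t-BuPyOX, which is (S)-4-tert-butyl-2-(2-pyridyl)-4,5-dihydrooxazole, is taken to attack the chromone on the same face as it does β-substituted cyclic enones, and this maps to 2R. If the sense proves opposite on this substrate, the (R)-ligand is used with nothing else changed. Prenyl means 3-methylbut-2-en-1-yl and TBS means tert-butyldimethylsilyl.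

## Route

Step 1
Reactants: 1 4-bromophenol; 2 prenyl bromide (two equivalents are incorporated)
Product: 4 4-bromo-2,6-diprenylphenol, via 4-bromo-2-prenylphenol 3 (not isolated)
Conditions: 2 (3 equiv), KOH (3 equiv), H2O, 0 °C to rt, vigorous stirring
Reagents that add atoms: none
Why: Ambident-phenoxide C-alkylation: in water the phenoxide oxygen is tied up by hydrogen bonding, so the allylic bromide is attacked in SN2 fashion by the two free ortho carbons one after the other (para is blocked by bromine), a reaction type established for para-halophenols that keeps the linear prenyl connectivity.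

Step 2
Reactants: 4 4-bromo-2,6-diprenylphenol
Product: 5 (4-bromo-2,6-diprenylphenoxy)(tert-butyl)dimethylsilane
Conditions: TBSCl, imidazole, DMAP (cat.), DMF, 40 °C
Reagents that add atoms: tert-butyldimethylsilyl chloride, CC(C)(C)[Si](C)(C)Cl
Why: Imidazole-promoted O-silylation of a hindered phenol, which removes the acidic proton before the organolithium step and hides the ortho-prenylphenol motif from divalent palladium in step 5, the aryl bromide and the alkenes being inert.

Step 3
Reactants: 5 (4-bromo-2,6-diprenylphenoxy)(tert-butyl)dimethylsilane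
Product: 8 [4-(tert-butyldimethylsilyloxy)-3,5-diprenylphenyl]boronic acid, via aryllithium 6 (not isolated), via lithium aryltriisopropoxyborate 7 (not isolated)
Conditions: B(OiPr)3, THF/toluene, −78 °C, n-BuLi added dropwise, warm to −20 °C; then 1 M HCl, 0 °C
Reagents that add atoms: triisopropyl borate, CC(C)OB(OC(C)C)OC(C)C; water, O
Why: Bromine–lithium exchange under in situ quench conditions: exchange at −78 °C is faster than attack of n-BuLi on the borate or deprotonation of the benzylic-allylic CH2 groups, 6 is captured at once as the ate complex 7, and brief cold aqueous acid hydrolyses the B–OiPr bonds without touching the aryl silyl ether or the trisubstituted alkenes.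

Step 4
Reactants: 9 7-hydroxychromone
Product: 10 7-(tert-butyldimethylsilyloxy)chromen-4-one
Conditions: TBSCl, imidazole, CH2Cl2/DMF, rt
Reagents that add atoms: tert-butyldimethylsilyl chloride, CC(C)(C)[Si](C)(C)Cl
Why: Standard O-silylation of the only acidic OH, which makes the chromone soluble in chlorinated solvent and keeps a free phenol away from the cationic palladium catalyst of the next step.

Step 5
Reactants: 8 [4-(tert-butyldimethylsilyloxy)-3,5-diprenylphenyl]boronic acid; 10 7-(tert-butyldimethylsilyloxy)chromen-4-one
Product: 11 (2R)-7-(tert-butyldimethylsilyloxy)-2-[4-(tert-butyldimethylsilyloxy)-3,5-diprenylphenyl]chroman-4-one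
Conditions: 8 (1.5–2 equiv), Pd(OCOCF3)2 (5 mol %), (S)-t-BuPyOX (6 mol %), NH4PF6 (30 mol %), H2O (5 equiv), ClCH2CH2Cl, 60 °C
Reagents that add atoms: none
Why: Palladium-catalysed asymmetric conjugate addition of an arylboronic acid to a chromone (the palladium counterpart of the Hayashi–Miyaura 1,4-addition): transmetalation gives a cationic aryl–palladium PyOX complex, migratory insertion into C2=C3 is enantiodetermining with the tert-butyl group of the ligand shielding one face so that the aryl group is delivered to give 2R, the anti relationship of Pd and C2–H in the ring rules out β-hydride elimination, and water protonates the palladium enolate, while the meta-placed trisubstituted prenyl alkenes are too remote and too hindered to insert.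

Step 6
Reactants: 11 (2R)-bis-TBS flavanone
Product: 13 (2R)-7,4'-dihydroxy-3',5'-diprenylflavanone, via 4'-O-TBS-7-hydroxyflavanone 12 (not isolated)
Conditions: Bu4NF (2.4 equiv), AcOH (3 equiv), THF, 0 °C to rt; pH 6 phosphate work-up, used promptly
Reagents that add atoms: none
Why: Fluoride-induced cleavage of aryl silyl ethers, the unhindered electron-poor 7-O-silyl group leaving first and the flanked 4'-O-silyl group second, with acetic acid protonating each phenoxide as it forms so that the 4'-phenoxide cannot push ring C open by a retro-oxa-Michael reaction and the C2 configuration is kept.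

Step 7
Reactants: 13 (2R)-7,4'-dihydroxy-3',5'-diprenylflavanone
Product: 15 ent-abyssinone III [(2R)-7-hydroxy-2-(2,2-dimethyl-8-prenyl-2H-chromen-6-yl)chroman-4-one], via ortho-quinone methide 14 (not isolated)
Conditions: DDQ (1.0 equiv), anhydrous toluene/1,4-dioxane, rt (to 40 °C if slow), Ar, dark; filter off the hydroquinone, short silica pad
Reagents that add atoms: none
Why: DDQ forms a charge-transfer complex with the electron-rich 2,6-dialkylphenol of ring B and removes a hydride from one ArCH2CH=CMe2 methylene together with the phenolic proton, which gives the vinyl-extended ortho-quinone methide 14. The six-membered ring D then closes by thermal disrotatory oxa-6π electrocyclisation of the oxatriene O=C4'–C5'=CH–CH=CMe2, forming the O–CMe2 bond and restoring the aromaticity of ring B, which is the well-known DDQ oxidative cyclisation of ortho-prenylphenols to 2,2-dimethyl-2H-chromenes. No stereocentre is created, and C2 stays as set in step 5 because no base is present that could open ring C. No choice between the two prenyl groups is required, since rotation about C2–C1' interchanges them and closure of either one gives the same compound 15. Chemoselectivity over the para-benzylic C2–H is secured by the substrate itself, because the CH2 is benzylic and allylic with a dimethyl-stabilised terminus and is the better hydride donor, whereas C2–H is flanked by the withdrawing CH2C=O unit and by an aryloxy oxygen whose lone pair is drawn into the C4 carbonyl, and dehydrogenation of ring C to a flavone needs far more forcing conditions. Further oxidation is held back because 15 has no free phenol on ring B and only one equivalent of oxidant is supplied.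

## Compound list

1 | 4-bromophenol | Oc1ccc(Br)cc1 | starting material
2 | prenyl bromide (1-bromo-3-methylbut-2-ene) | CC(C)=CCBr | starting material
3 | 4-bromo-2-prenylphenol | CC(C)=CCc1cc(Br)ccc1O | intermediate
4 | 4-bromo-2,6-diprenylphenol | CC(C)=CCc1cc(Br)cc(CC=C(C)C)c1O | intermediate
5 | (4-bromo-2,6-diprenylphenoxy)(tert-butyl)dimethylsilane | CC(C)=CCc1cc(Br)cc(CC=C(C)C)c1O[Si](C)(C)C(C)(C)C | intermediate
6 | [4-(tert-butyldimethylsilyloxy)-3,5-diprenylphenyl]lithium | CC(C)=CCc1cc([Li])cc(CC=C(C)C)c1O[Si](C)(C)C(C)(C)C | intermediate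
7 | lithium [4-(tert-butyldimethylsilyloxy)-3,5-diprenylphenyl]triisopropoxyborate | CC(C)=CCc1cc(cc(CC=C(C)C)c1O[Si](C)(C)C(C)(C)C)[B-](OC(C)C)(OC(C)C)OC(C)C.[Li+] | intermediate
8 | [4-(tert-butyldimethylsilyloxy)-3,5-diprenylphenyl]boronic acid | CC(C)=CCc1cc(B(O)O)cc(CC=C(C)C)c1O[Si](C)(C)C(C)(C)C | intermediate
9 | 7-hydroxychromone | O=c1ccoc2cc(O)ccc12 | starting material
10 | 7-(tert-butyldimethylsilyloxy)chromen-4-one | O=c1ccoc2cc(O[Si](C)(C)C(C)(C)C)ccc12 | intermediate
11 | (2R)-7-(tert-butyldimethylsilyloxy)-2-[4-(tert-butyldimethylsilyloxy)-3,5-diprenylphenyl]chroman-4-one | CC(C)=CCc1cc([C@H]2CC(=O)c3ccc(O[Si](C)(C)C(C)(C)C)cc3O2)cc(CC=C(C)C)c1O[Si](C)(C)C(C)(C)C | intermediate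
12 | (2R)-2-[4-(tert-butyldimethylsilyloxy)-3,5-diprenylphenyl]-7-hydroxychroman-4-one | CC(C)=CCc1cc([C@H]2CC(=O)c3ccc(O)cc3O2)cc(CC=C(C)C)c1O[Si](C)(C)C(C)(C)C | intermediate
13 | (2R)-7,4'-dihydroxy-3',5'-diprenylflavanone | CC(C)=CCc1cc([C@H]2CC(=O)c3ccc(O)cc3O2)cc(CC=C(C)C)c1O | intermediate
14 | ortho-quinone methide of ring B, (Z)-exocyclic C5'=CH–CH=CMe2, 2R | CC(C)=CCC1=CC([C@H]2CC(=O)c3ccc(O)cc3O2)=C/C(=C/C=C(C)C)C1=O | intermediate
15 | ent-abyssinone III, (2R)-7-hydroxy-2-(2,2-dimethyl-8-prenyl-2H-chromen-6-yl)chroman-4-one | CC(C)=CCc1cc([C@H]2CC(=O)c3ccc(O)cc3O2)cc2c1OC(C)(C)C=C2 | target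

## Step count

Total step count: 7.
Longest linear sequence: 6 (steps 1, 2, 3, 5, 6, 7).

## Steps most likely to fail

**Step 7.**
- What may go wrong:
  - Hydride loss from C2–H may compete and dehydrogenate ring C.
  - The quinone methide may be trapped or may oligomerise before it closes.
  - The remaining prenyl group may be oxidised slowly.
  - The acidic hydroquinone may erode the configuration at C2.
- Fallback: a hydride-abstracting oxidant is avoided by using electrophilic seleno-etherification followed by elimination.
  - The fallback sets out from 13. PhSeCl (1.0 equiv, CH2Cl2, −78 °C) forms a seleniranium ion on one prenyl group.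
  - The 4'-OH opens it at the tertiary carbon in a 6-endo mode. This gives (2R)-7-hydroxy-2-[2,2-dimethyl-3-(phenylselanyl)-8-prenylchroman-6-yl]chroman-4-one F1 as both C3'' epimers.
  - H2O2 (THF, 0 °C to rt) oxidises it to the selenoxide F2.
  - F2 undergoes syn elimination toward the only β-hydrogens, those at the benzylic C4'', and the fallback comes back to the route at 15.

**Step 5.**
- What may go wrong:
  - Facial selectivity may erode with an electron-rich para-oxygenated arylboronic acid.
  - Protodeboronation may outrun transmetalation.
  - The cationic divalent palladium may engage the prenyl alkenes.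
- Fallback: ring C is closed by an organocatalytic step in place of the C2–C1' coupling.
  - The fallback sets out from 5. Br/Li exchange (n-BuLi, THF, −78 °C) and DMF give 4-(tert-butyldimethylsilyloxy)-3,5-diprenylbenzaldehyde F3.
  - Commercial methyl 2,4-dihydroxybenzoate is silylated at the non-chelated 4-OH (TBSCl, imidazole) to methyl 4-(tert-butyldimethylsilyloxy)-2-hydroxybenzoate F4.
  - A crossed Claisen condensation of F4 with the excess lithium enolate of tert-butyl acetate (LiN(iPr)2, THF, −78 to 0 °C) gives tert-butyl 3-[4-(tert-butyldimethylsilyloxy)-2-hydroxyphenyl]-3-oxopropanoate F5.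
  - Knoevenagel condensation of F3 with F5 (piperidine/AcOH cat., toluene, molecular sieves) gives the alkylidene β-keto ester F6.
  - Enantioselective intramolecular oxa-Michael addition follows in toluene at −25 °C. The catalyst is a 9-amino(9-deoxy)-epi-cinchona thiourea with a 3,5-bis(trifluoromethyl)phenyl group, and the member of the quinine/quinidine pseudo-enantiomeric pair that directs closure to 2R is chosen. This gives the tert-butyl (2R)-4-oxochroman-3-carboxylate F7.
  - TsOH in toluene at 80 °C removes the ester with decarboxylation, and the fallback comes back to the route at 11.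

**Step 1.**
- What may go wrong:
  - O-alkylation may compete with C-alkylation.
  - The reaction may stop after the first prenylation.
  - Prenyl bromide may hydrolyse.
  - A second alkylation may occur on an already substituted ortho carbon.
- Fallback: halogen-directed cross-coupling replaces phenoxide alkylation.
  - The fallback sets out from 1. Double ortho-iodination (N-iodosuccinimide, cat. TsOH, MeCN) gives 4-bromo-2,6-diiodophenol F8.
  - Silylation (TBSCl, imidazole, DMF) gives (4-bromo-2,6-diiodophenoxy)(tert-butyl)dimethylsilane F9.
  - A double Stille coupling with tributyl(prenyl)stannane (Pd(PPh3)4, DMF, 80 °C) engages the two C–I bonds in preference to the C–Br bond and delivers the linear prenyl groups.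
  - The fallback comes back to the route at 5.

## Further compounds

F1 | step 7 | (2R)-7-hydroxy-2-[2,2-dimethyl-3-(phenylselanyl)-8-prenylchroman-6-yl]chroman-4-one (both C3'' epimers) | CC(C)=CCc1cc([C@H]2CC(=O)c3ccc(O)cc3O2)cc2c1OC(C)(C)C([Se]c3ccccc3)C2
F2 | step 7 | selenoxide of F1 | CC(C)=CCc1cc([C@H]2CC(=O)c3ccc(O)cc3O2)cc2c1OC(C)(C)C([Se](=O)c3ccccc3)C2
F3 | step 5 | 4-(tert-butyldimethylsilyloxy)-3,5-diprenylbenzaldehyde | CC(C)=CCc1cc(C=O)cc(CC=C(C)C)c1O[Si](C)(C)C(C)(C)C
F4 | step 5 | methyl 4-(tert-butyldimethylsilyloxy)-2-hydroxybenzoate | COC(=O)c1ccc(O[Si](C)(C)C(C)(C)C)cc1O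
F5 | step 5 | tert-butyl 3-[4-(tert-butyldimethylsilyloxy)-2-hydroxyphenyl]-3-oxopropanoate | CC(C)(C)OC(=O)CC(=O)c1ccc(O[Si](C)(C)C(C)(C)C)cc1O
F6 | step 5 | tert-butyl 2-[4-(tert-butyldimethylsilyloxy)-2-hydroxybenzoyl]-3-[4-(tert-butyldimethylsilyloxy)-3,5-diprenylphenyl]prop-2-enoate (alkene geometry not fixed) | CC(C)(C)OC(=O)C(=Cc1cc(CC=C(C)C)c(O[Si](C)(C)C(C)(C)C)c(CC=C(C)C)c1)C(=O)c1ccc(O[Si](C)(C)C(C)(C)C)cc1O
F7 | step 5 | tert-butyl (2R)-7-(tert-butyldimethylsilyloxy)-2-[4-(tert-butyldimethylsilyloxy)-3,5-diprenylphenyl]-4-oxochroman-3-carboxylate (C3 labile) | CC(C)=CCc1cc([C@H]2C(C(=O)OC(C)(C)C)C(=O)c3ccc(O[Si](C)(C)C(C)(C)C)cc3O2)cc(CC=C(C)C)c1O[Si](C)(C)C(C)(C)C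
F8 | step 1 | 4-bromo-2,6-diiodophenol | Oc1c(I)cc(Br)cc1I
F9 | step 1 | (4-bromo-2,6-diiodophenoxy)(tert-butyl)dimethylsilane | CC(C)(C)[Si](C)(C)Oc1c(I)cc(Br)cc1I
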